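**Retrosynthetic overview**
- Ester C3–O bond: target ⇒ trans-(2R,3S)-dihydrobenzofuran-3-ol + (Z)-4-acetoxy-2-methylbut-2-enoic acid, whose Z geometry is taken from a butenolide ring.
- C2–C3 and O1–C2 bonds: dihydrobenzofuranol ⇒ 5-acetyl-2,4-dihydroxybenzaldehyde + a chiral methallyl sulfonium ylide. C2 and C3 both carry oxygen and are acceptor carbons by nature; C2 is used as a donor (sulfonium-stabilised carbanion, an α-aryloxy-methallyl anion equivalent) and the sulfonium then leaves.
- Arene: the aldehyde ⇒ 2,4-dihydroxybenzaldehyde by C5 acetylation.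
- Ring order: the benzene ring is bought; a transient oxirane forms first and is opened by the ortho phenoxide to give the dihydrofuran ring, the only ring built.

Assumption: the (1S,4S,5S)-sulfide is taken to be the enantiomer whose ylides give (S,S)-trans-epoxides; if the sense is the reverse, its enantiomer is used and nothing else changes.

**Step 1**
Reactants: 1 2,4-dihydroxybenzaldehyde
Product: 2 5-acetyl-2,4-dihydroxybenzaldehyde
Conditions: AcOH, BF3·OEt2 (4 equiv), 90 °C; then H2O, 60 °C
Reagents that add atoms: acetic acid CC(=O)O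
Why: Friedel–Crafts (Nencki-type) C-acetylation at C5, which is para to one hydroxyl, ortho to the other and unhindered (C3 lies between both hydroxyls), the same selectivity that gives 4,6-diacetylresorcinol from resacetophenone; no stereocenter is formed.

**Step 2**
Reactants: 3 (1S,4S,5S)-isothiocineole; 4 3-bromo-2-methylprop-1-ene
Product: 5 (1S,4S,5S)-4,7,7-trimethyl-6-(2-methylprop-2-en-1-yl)-6-thiabicyclo[3.2.1]octan-6-ium tetrafluoroborate
Conditions: NaBF4 (3 equiv), CH2Cl2/H2O, rt, 24 h
Reagents that add atoms: sodium tetrafluoroborate [Na+].F[B-](F)(F)F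
Why: SN2 S-alkylation of the thioether by the allylic bromide, pulled forward by exchange of bromide for non-nucleophilic tetrafluoroborate; sulfur reacts on its less hindered lone pair, so one sulfonium diastereomer is expected, and no carbon stereocenter is created.

**Step 3**
Reactants: 2 5-acetyl-2,4-dihydroxybenzaldehyde; 5 the methallyl sulfonium tetrafluoroborate
Product: 8 1-[(2R,3S)-3,6-dihydroxy-2-(prop-1-en-2-yl)-2,3-dihydro-1-benzofuran-5-yl]ethan-1-one, via sulfonium ylide 6 (not isolated), via trans-vinyl epoxide 7 (not isolated)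
Conditions: 5 (1.3 equiv), KOH (3.5 equiv, added last), MeCN/H2O 9:1, 0 °C → rt, then 45 °C, 2 h; pH 6 buffer work-up; sulfide 3 recovered
Reagents that add atoms: none
Why: Proposed new method: the ylide carbon, which becomes the oxygen-bearing C2 and is by nature an acceptor carbon like the aldehyde carbon, attacks the aldehyde as a sulfonium-stabilised carbanion in a chiral-sulfide Corey–Chaykovsky epoxidation through the anti betaine to the (2S,3S)-trans-epoxide 7 (the sulfide shields one ylide face; this sets C3 = S), and the ortho phenoxide, the only nucleophile that can reach, then opens the oxirane at the allylic carbon in a 5-endo SN2 step with inversion (this sets C2 = R and the trans relationship), overall a formal [4+1] annulation; the closest known reactions are the isothiocineole-mediated asymmetric epoxidation of aryl aldehydes with allylic sulfonium salts and the spontaneous closure of 2-hydroxystilbene oxides to trans-2-aryl-2,3-dihydrobenzofuran-3-ols, and what is new is the unprotected phenoxide aldehyde and the ring closure in the same flask.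

**Step 4**
Reactants: 9 3-methylfuran-2(5H)-one
Product: 11 (Z)-4-acetoxy-2-methylbut-2-enoic acid, via sodium (Z)-4-hydroxy-2-methylbut-2-enoate 10 (not isolated)
Conditions: NaOH (1.02 equiv), H2O, 0 °C → rt; evaporate; Ac2O (3 equiv), pyridine, DMAP (5 mol%), 0 °C; H2O; cold 1 M HCl to pH 3, EtOAc
Reagents that add atoms: sodium hydroxide [Na+].[OH-]; acetic anhydride CC(=O)OC(C)=O
Why: Lactone saponification gives the hydroxy carboxylate with the Z geometry inherited from the ring, and DMAP-catalysed O-acetylation of the primary allylic hydroxyl while the acid is still its salt traps it before acidification, when the free hydroxy acid would relactonise; no stereocenter, Z alkene retained.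

**Step 5**
Reactants: 11 (Z)-4-acetoxy-2-methylbut-2-enoic acid; 8 the (2R,3S)-alcohol
Product: 13 (2R,3S)-5-acetyl-6-hydroxy-2-(prop-1-en-2-yl)-2,3-dihydro-1-benzofuran-3-yl (2Z)-4-(acetyloxy)-2-methylbut-2-enoate, via acid chloride 12 (not isolated)
Conditions: 11 (1.15 equiv), 1-chloro-N,N,2-trimethylprop-1-en-1-amine (1.2 equiv), CH2Cl2, 0 °C, 1 h; then 8, pyridine (3 equiv), CH2Cl2, −20 → 0 °C
Reagents that add atoms: none
Why: Neutral acyl chloride formation with Ghosez's reagent followed by pyridine-mediated O-acylation of the secondary benzylic alcohol; the phenol is hydrogen-bonded to the ortho acetyl and reacts much more slowly, no DMAP or trialkylamine is present to isomerise the Z enoate, and the C3–O bond is untouched, so (2R,3S) is retained.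

**Compound list**
1 | 2,4-dihydroxybenzaldehyde | O=Cc1ccc(O)cc1O | starting material
2 | 5-acetyl-2,4-dihydroxybenzaldehyde | CC(=O)c1cc(C=O)c(O)cc1O | intermediate
3 | (1S,4S,5S)-isothiocineole, (1S,4S,5S)-4,7,7-trimethyl-6-thiabicyclo[3.2.1]octane | C[C@H]1CC[C@H]2C[C@@H]1SC2(C)C | starting material
4 | 3-bromo-2-methylprop-1-ene (methallyl bromide) | C=C(C)CBr | starting material
5 | (1S,4S,5S)-4,7,7-trimethyl-6-(2-methylprop-2-en-1-yl)-6-thiabicyclo[3.2.1]octan-6-ium tetrafluoroborate (one diastereomer at sulfur, not specified in the SMILES) | C[C@H]1CC[C@H]2C[C@@H]1[S+](CC(C)=C)C2(C)C.F[B-](F)(F)F | intermediate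
6 | sulfonium ylide of 5 (carbanion on the S-CH of the methallyl group; sulfur configuration not specified) | C[C@H]1CC[C@H]2C[C@@H]1[S+]([CH-]C(C)=C)C2(C)C | intermediate
7 | 1-{2,4-dihydroxy-5-[(2S,3S)-3-(prop-1-en-2-yl)oxiran-2-yl]phenyl}ethan-1-one (trans-epoxide, present as its phenoxide) | C=C(C)[C@@H]1O[C@H]1c1cc(C(C)=O)c(O)cc1O | intermediate
8 | 1-[(2R,3S)-3,6-dihydroxy-2-(prop-1-en-2-yl)-2,3-dihydro-1-benzofuran-5-yl]ethan-1-one (trans) | C=C(C)[C@H]1Oc2cc(O)c(C(C)=O)cc2[C@@H]1O | intermediate
9 | 3-methylfuran-2(5H)-one | CC1=CCOC1=O | starting material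
10 | sodium (Z)-4-hydroxy-2-methylbut-2-enoate | [Na+].[O-]C(=O)/C(C)=C\CO | intermediate
11 | (Z)-4-acetoxy-2-methylbut-2-enoic acid | OC(=O)/C(C)=C\COC(C)=O | intermediate
12 | (Z)-4-acetoxy-2-methylbut-2-enoyl chloride | ClC(=O)/C(C)=C\COC(C)=O | intermediate
13 | (2R,3S)-5-acetyl-6-hydroxy-2-(prop-1-en-2-yl)-2,3-dihydro-1-benzofuran-3-yl (2Z)-4-(acetyloxy)-2-methylbut-2-enoate | C=C(C)[C@H]1Oc2cc(O)c(C(C)=O)cc2[C@@H]1OC(=O)/C(C)=C\COC(C)=O | target

**Totals**
Total step count: 5. Longest linear sequence: 3 steps (step 1 → step 3 → step 5); steps 2 and 4 are one-step side branches.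

**Steps most likely to fail, with fallbacks**

Risk 1, step 3. The dianion of 2 is a poor electrophile and may self-condense (aldehyde with acetyl) before the ylide adds. The electron-rich epoxide may also ionise at the benzylic carbon and erode the trans ratio or the ee. The fallback sets out from 2 and comes back at 8. Both phenols are silylated (t-BuMe2SiCl, imidazole, DMF) to give 5-acetyl-2,4-bis(tert-butyldimethylsilyloxy)benzaldehyde F1. The ylide is preformed from 5 (KN(SiMe3)2, THF, −78 °C) and now meets an ordinary aryl aldehyde, giving the isolable 1-{2,4-bis(tert-butyldimethylsilyloxy)-5-[(2S,3S)-3-(prop-1-en-2-yl)oxiran-2-yl]phenyl}ethan-1-one F2. Bu4NF in THF at 0 °C then frees the phenoxides, and the ortho one closes onto the oxirane (through 7) to give 8.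

Risk 2, step 5. The activated Z acid may isomerise to the E (tiglate-type) ester, and the phenol may be acylated as well. The fallback sets out from 8 and comes back at 13, building the Z alkene on the substrate. Methyl 2-[bis(2,2,2-trifluoroethoxy)phosphoryl]propanoate is cleaved with Me3SnOH to 2-[bis(2,2,2-trifluoroethoxy)phosphoryl]propanoic acid F6. This acid cannot isomerise, so it is coupled to 8 with EDC·HCl and catalytic DMAP to give (2R,3S)-5-acetyl-6-hydroxy-2-(prop-1-en-2-yl)-2,3-dihydro-1-benzofuran-3-yl 2-[bis(2,2,2-trifluoroethoxy)phosphoryl]propanoate F7 (mixture of epimers at the phosphonate carbon). Still–Gennari olefination of F7 with 2-oxoethyl acetate (KN(SiMe3)2 2.1 equiv, 18-crown-6, THF, −78 °C) gives the Z-trisubstituted enoate 13.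

Risk 3, step 4. Mixed-anhydride formation at the carboxylate may outrun O-acetylation and return the butenolide 9. The fallback sets out from 9 and comes back at 11, and never passes through a free Z-hydroxy acid. i-Bu2AlH (CH2Cl2, −78 → 0 °C) reduces the lactone to (Z)-2-methylbut-2-ene-1,4-diol F3. Pseudomonas cepacia lipase with vinyl acetate acetylates the less hindered hydroxyl, remote from the methyl group, to give (Z)-4-hydroxy-3-methylbut-2-en-1-yl acetate F4. TEMPO/PhI(OAc)2 gives (Z)-4-acetoxy-2-methylbut-2-enal F5, which is oxidised at once with NaClO2/NaH2PO4/2-methylbut-2-ene to 11.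

**Further compounds**
F1 | step 3 | 5-acetyl-2,4-bis(tert-butyldimethylsilyloxy)benzaldehyde | CC(=O)c1cc(C=O)c(O[Si](C)(C)C(C)(C)C)cc1O[Si](C)(C)C(C)(C)C
F2 | step 3 | 1-{2,4-bis(tert-butyldimethylsilyloxy)-5-[(2S,3S)-3-(prop-1-en-2-yl)oxiran-2-yl]phenyl}ethan-1-one | C=C(C)[C@@H]1O[C@H]1c1cc(C(C)=O)c(O[Si](C)(C)C(C)(C)C)cc1O[Si](C)(C)C(C)(C)C
F3 | step 4 | (Z)-2-methylbut-2-ene-1,4-diol | OC/C=C(/C)CO
F4 | step 4 | (Z)-4-hydroxy-3-methylbut-2-en-1-yl acetate | CC(=O)OC/C=C(/C)CO
F5 | step 4 | (Z)-4-acetoxy-2-methylbut-2-enal | CC(=O)OC/C=C(/C)C=O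
F6 | step 5 | 2-[bis(2,2,2-trifluoroethoxy)phosphoryl]propanoic acid | CC(C(=O)O)P(=O)(OCC(F)(F)F)OCC(F)(F)F
F7 | step 5 | (2R,3S)-5-acetyl-6-hydroxy-2-(prop-1-en-2-yl)-2,3-dihydro-1-benzofuran-3-yl 2-[bis(2,2,2-trifluoroethoxy)phosphoryl]propanoate | C=C(C)[C@H]1Oc2cc(O)c(C(C)=O)cc2[C@@H]1OC(=O)C(C)P(=O)(OCC(F)(F)F)OCC(F)(F)F
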